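With the chain numbered from C1 (enoic carboxyl) to C13, the C4–C5 oxirane (C3 and C6 cis, oxygen anti to the C7 methyl) is the only stereochemical array of the western half, and C3–C8 can be folded into a six-membered carbocycle. The route therefore sets this array on (R)-3,5-dimethylcyclohex-2-enone: one nucleophilic epoxidation forms both oxirane C–O bonds (C5–O, C4–O) and two stereocentres, the ring methyl (C7) directing oxygen to the opposite face while ring fusion enforces the cis oxirane. The template bond C3–C8 is then cut (α'-hydroxylation, methyl addition, glycol cleavage) to unveil a C3 methyl ketone and a C8 aldehyde, which are extended by a Wittig union with an aldol-derived C9–C13 ylide and a Horner–Wadsworth–Emmons olefination.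

Key step: step 6

Remark: centres that arise as mixtures and are erased later (spiro carbon of 2, C2 of 3 and 4, sulfur of 4, carbinol carbons of 10 and 11) are left undefined in the SMILES.

**Ring template and its opening (steps 1–8)**

Step 1
Reactants: 1 (R)-(+)-pulegone
Product: 2 (6R)-2,2,6-trimethyl-1-oxaspiro[2.5]octan-4-one (pulegone oxide; both spiro epimers)
Conditions: 30% aq. H2O2, LiOH·H2O (cat.), MeOH, 0 °C to rt
Reagents that add atoms: hydrogen peroxide, SMILES OO
Why: Weitz–Scheffer nucleophilic epoxidation of the tetrasubstituted enone is a standard transformation of pulegone, and the new spiro centre is irrelevant because that carbon loses its substituent in step 2.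

Step 2
Reactants: 2 pulegone oxide
Product: 3 (5R)-5-methyl-2-(phenylsulfanyl)cyclohexan-1-one (both C2 epimers)
Conditions: PhSH (1.2 equiv), NaH (0.2 equiv), THF, reflux
Reagents that add atoms: thiophenol, SMILES Sc1ccccc1
Why: Thiolate opens the oxirane at the carbonyl-activated ring carbon and the resulting β-alkoxide fragments by retro-aldol loss of acetone, which leaves the remote methyl-bearing centre untouched and a sulfur-bearing carbon whose configuration does not matter.

Step 3
Reactants: 3 (5R)-5-methyl-2-(phenylsulfanyl)cyclohexan-1-one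
Product: 5 (R)-5-methylcyclohex-2-en-1-one, via sulfoxide 4 (not isolated)
Conditions: mCPBA (1.0 equiv), CH2Cl2, −78 °C; then CaCO3, toluene, 110 °C
Reagents that add atoms: none
Why: Sulfide oxidation followed by thermal syn-elimination of the α-sulfinyl ketone (sulfoxide pyrolysis) can place the double bond only between C2 and C3, so the enone forms regiospecifically with the methyl centre intact.

Step 4
Reactants: 5 (R)-5-methylcyclohex-2-en-1-one
Product: 6 trimethyl{[(3R,5R)-3,5-dimethylcyclohex-1-en-1-yl]oxy}silane (methyl groups trans)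
Conditions: Me2CuLi (from MeLi and CuI), Me3SiCl, THF, −78 °C; Et3N quench
Reagents that add atoms: lithium dimethylcuprate, SMILES [Li+].C[Cu-]C; chlorotrimethylsilane, SMILES C[Si](C)(C)Cl
Why: Chlorosilane-accelerated cuprate conjugate addition delivers methyl anti to the ring methyl (the new centre is erased in step 5) and traps the enolate regiospecifically as the silyl enol ether.

Step 5
Reactants: 6 silyl enol ether
Product: 7 (R)-3,5-dimethylcyclohex-2-en-1-one
Conditions: Pd(OAc)2 (10 mol %), O2 (1 atm), DMSO, rt
Reagents that add atoms: none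
Why: Saegusa–Ito oxidation dehydrogenates the regiodefined enol ether across C2–C3 and so returns the enone with its new β-methyl group, without touching the C5 stereocentre.

Step 6
Reactants: 7 (R)-3,5-dimethylcyclohex-2-en-1-one
Product: 8 (1R,4R,6R)-4,6-dimethyl-7-oxabicyclo[4.1.0]heptan-2-one (oxirane oxygen trans to the C4 methyl)
Conditions: 30% aq. H2O2, NaOH (0.3 equiv), MeOH, 0 °C
Reagents that add atoms: hydrogen peroxide, SMILES OO
Why: Hydroperoxide anion adds reversibly to the methyl-bearing β-carbon (future C5) and the enolate carbon (future C4) then displaces hydroxide from the proximal peroxide oxygen, so both oxirane C–O bonds arise in one operation. This is a Weitz–Scheffer epoxidation, with the alkaline H2O2 epoxidation of carvone and of 3-methyl-substituted cyclohexenones as the closest analogies. The three-membered ring closes in a 3-exo-tet mode by SN2 attack of carbon on the O–O bond. The configuration at C5 is set by stereoelectronically preferred axial attack on the half-chair from the face opposite the pseudo-equatorial ring methyl (future C7), and C4 is not independent because an oxirane fused to a six-membered ring must be cis, which also places C3 and C6 cis on the oxirane. Only diastereofacial selectivity is needed, since the enone fixes regio- and chemoselectivity, and the single resident stereocentre should secure it; a minor cis-epoxide should be removable by chromatography.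

Step 7
Reactants: 8 epoxy ketone
Product: 10 (1R,4R,6R)-3-hydroxy-4,6-dimethyl-7-oxabicyclo[4.1.0]heptan-2-one (both C3 epimers), via potassium enolate 9 (not isolated)
Conditions: KN(SiMe3)2, THF, −78 °C; 2-(benzenesulfonyl)-3-phenyloxaziridine, −78 °C; AcOH quench
Reagents that add atoms: 2-(benzenesulfonyl)-3-phenyloxaziridine, SMILES O=S(=O)(c1ccccc1)N1OC1c1ccccc1
Why: Deprotonation can occur only at the CH2 flank (future C8), because the other α-carbon is the oxirane CH, and the enolate is hydroxylated by the N-sulfonyloxaziridine (Davis oxidation) to give a temporary carbinol centre of no stereochemical consequence.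

Step 8
Reactants: 10 α'-hydroxy epoxy ketone
Product: 11 2,4,6-trimethyl-7-oxabicyclo[4.1.0]heptane-2,3-diol (oxirane and C4 methyl centres as in 8; mixture at C2 and C3)
Conditions: MeMgCl (3 equiv), THF, −78 to −30 °C; aq. NH4Cl
Reagents that add atoms: methylmagnesium chloride, SMILES C[Mg]Cl
Why: After the first equivalent has deprotonated the hydroxyl, Grignard 1,2-addition to the alkoxide-chelated ketone installs the future C3 methyl group, while the trisubstituted oxirane is inert to MeMgCl at low temperature.

**C9–C13 phosphonium salt (steps 9–16)**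

Step 9
Reactants: 12 (R)-4-benzyloxazolidin-2-one, 13 3-(benzyloxy)propanoic acid
Product: 15 (R)-4-benzyl-3-[3-(benzyloxy)propanoyl]oxazolidin-2-one, via mixed anhydride 14 (not isolated)
Conditions: 13, pivaloyl chloride, Et3N, THF, −20 °C; then 12, LiCl, −20 °C to rt
Reagents that add atoms: none
Why: N-Acylation of the oxazolidinone through the mixed pivalic anhydride under LiCl/Et3N activation is the standard one-pot preparation of such imides.

Step 10
Reactants: 16 methyl 4-chlorobutanoate
Product: 17 4-chlorobutanal
Conditions: iBu2AlH (1.05 equiv), CH2Cl2, −78 °C; MeOH, aq. potassium sodium tartrate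
Reagents that add atoms: none
Why: Partial reduction of the ester with iBu2AlH at −78 °C stops at the tetrahedral aluminium hemiacetal, which releases the aldehyde on work-up for immediate use.

Step 11
Reactants: 15 imide, 17 4-chlorobutanal
Product: 19 (R)-4-benzyl-3-[(2R,3S)-2-[(benzyloxy)methyl]-6-chloro-3-hydroxyhexanoyl]oxazolidin-2-one, via boron enolate 18 (not isolated)
Conditions: Bu2BOTf, iPr2NEt, CH2Cl2, −78 to 0 °C; then 17, −78 to 0 °C; pH 7 buffer, MeOH, 30% H2O2, 0 °C
Reagents that add atoms: none
Why: In this Evans syn-aldol the dibutylboron Z-enolate reacts through a chair Zimmerman–Traxler transition state on the face away from the benzyl group of the (R)-auxiliary, which sets C12 (S) and C13 (R) in the required syn relationship, and the covalent boron enolate should not expel the β-benzyloxy group at low temperature.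

Step 12
Reactants: 19 aldol adduct
Product: 20 (R)-4-benzyl-3-[(2R,3S)-6-chloro-3-hydroxy-2-(hydroxymethyl)hexanoyl]oxazolidin-2-one
Conditions: H2 (1 atm), Pd(OH)2 on carbon, EtOAc, rt
Reagents that add atoms: none
Why: Neutral hydrogenolysis cleaves only the benzyl ether, since the primary alkyl chloride, the imide, the C-benzyl group of the auxiliary and both stereocentres are inert under these conditions.

Step 13
Reactants: 20 diol
Product: 21 (R)-4-benzyl-3-[(2R,3S)-3-[(tert-butyldimethylsilyl)oxy]-2-{[(tert-butyldimethylsilyl)oxy]methyl}-6-chlorohexanoyl]oxazolidin-2-one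
Conditions: tBuMe2SiOTf (2.5 equiv), 2,6-lutidine, CH2Cl2, −78 to 0 °C
Reagents that add atoms: tert-butyldimethylsilyl trifluoromethanesulfonate, SMILES CC(C)(C)[Si](C)(C)OS(=O)(=O)C(F)(F)F
Why: The silyl triflate with a hindered pyridine base silylates both the primary and the hindered secondary hydroxyl without generating an alkoxide that could undergo retro-aldol cleavage or attack the imide.

Step 14
Reactants: 21 bis-silyl imide
Product: 23 (2R,3S)-3-[(tert-butyldimethylsilyl)oxy]-2-{[(tert-butyldimethylsilyl)oxy]methyl}-6-chlorohexanoic acid, via peroxy acid 22 (not isolated)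
Conditions: LiOH, 30% H2O2, THF/H2O, 0 °C; aq. Na2SO3; HCl to pH 3
Reagents that add atoms: hydrogen peroxide (as lithium hydroperoxide), SMILES OO
Why: Lithium hydroperoxide attacks the exocyclic imide carbonyl selectively even in hindered substrates (standard auxiliary cleavage), sulfite reduces the peracid, and the cold conditions with both hydroxyls blocked should preserve the α-centre and the alkyl chloride.

Step 15
Reactants: 23 acid
Product: 24 2-(trimethylsilyl)ethyl (2R,3S)-3-[(tert-butyldimethylsilyl)oxy]-2-{[(tert-butyldimethylsilyl)oxy]methyl}-6-chlorohexanoate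
Conditions: Me3SiCH2CH2OH, EDC·HCl, DMAP (cat.), CH2Cl2, 0 °C to rt
Reagents that add atoms: 2-(trimethylsilyl)ethanol, SMILES C[Si](C)(C)CCO
Why: Steglich esterification with a primary alcohol is fast enough to avoid α-epimerization and gives an ester that is later removed by fluoride instead of hydroxide.

Step 16
Reactants: 24 chloro ester
Product: 26 {(4S,5R)-4-[(tert-butyldimethylsilyl)oxy]-5-{[(tert-butyldimethylsilyl)oxy]methyl}-6-oxo-6-[2-(trimethylsilyl)ethoxy]hexyl}triphenylphosphonium iodide, via alkyl iodide 25 (not isolated)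
Conditions: NaI, PPh3, NaHCO3, MeCN, 80 °C
Reagents that add atoms: triphenylphosphine, SMILES c1ccc(cc1)P(c1ccccc1)c1ccccc1; sodium iodide, SMILES [Na+].[I-]
Why: Finkelstein exchange followed by SN2 quaternization of triphenylphosphine converts the primary chloride into the phosphonium iodide under neutral conditions that the silyl ethers and the ester tolerate.

**Olefination reagent (step 17)**

Step 17
Reactants: 27 (diethoxyphosphoryl)acetic acid
Product: 28 2-(trimethylsilyl)ethyl 2-(diethoxyphosphoryl)acetate
Conditions: Me3SiCH2CH2OH, EDC·HCl, DMAP (cat.), CH2Cl2, 0 °C to rt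
Reagents that add atoms: 2-(trimethylsilyl)ethanol, SMILES C[Si](C)(C)CCO
Why: Steglich esterification provides the Horner–Wadsworth–Emmons reagent with the same fluoride-labile ester as the C13 carboxyl, so that one final reagent can free both acids.

**Union and end game (steps 18–22)**

Step 18
Reactants: 11 diol
Product: 29 (2R)-3-[(2R,3R)-3-acetyl-2-methyloxiran-2-yl]-2-methylpropanal
Conditions: NaIO4, THF/pH 7 phosphate buffer, 0 °C to rt; used at once
Reagents that add atoms: none
Why: Periodate (Malaprade) cleavage of the only vicinal diol severs the template bond C3–C8 under neutral conditions and releases the C3 methyl ketone and the C8 aldehyde without epimerizing C7 or touching the oxirane.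

Step 19
Reactants: 29 keto aldehyde, 26 phosphonium iodide
Product: 31 2-(trimethylsilyl)ethyl (2R,3S,6Z,8R)-9-[(2R,3R)-3-acetyl-2-methyloxiran-2-yl]-3-[(tert-butyldimethylsilyl)oxy]-2-{[(tert-butyldimethylsilyl)oxy]methyl}-8-methylnon-6-enoate, via phosphorus ylide 30 (not isolated)
Conditions: 26, NaN(SiMe3)2 (slightly less than 1 equiv per 26), THF, −78 to 0 °C; then 29, −78 to −20 °C
Reagents that add atoms: none
Why: Wittig olefination by the non-stabilized ylide is far faster at the aldehyde than at the methyl ketone at −78 °C, the low temperature and absence of excess base limit enolization at C7, and the expected Z geometry is immaterial because the alkene is saturated in step 20.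

Step 20
Reactants: 31 alkene
Product: 32 2-(trimethylsilyl)ethyl (2R,3S,8S)-9-[(2R,3R)-3-acetyl-2-methyloxiran-2-yl]-3-[(tert-butyldimethylsilyl)oxy]-2-{[(tert-butyldimethylsilyl)oxy]methyl}-8-methylnonanoate
Conditions: KO2CN=NCO2K (excess), AcOH (slow addition), pyridine/MeOH, 0 °C to rt
Reagents that add atoms: none
Why: Diimide generated from the azodicarboxylate salt (no hydrazine or sulfonylhydrazide that could condense with the epoxy ketone) transfers H2 concertedly to the unhindered disubstituted alkene and neither reduces the ketone, opens the oxirane nor moves the double bond towards the allylic C7 centre.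

Step 21
Reactants: 32 ketone, 28 phosphonate
Product: 34 bis[2-(trimethylsilyl)ethyl] (2E,4S,5R,7S,12S,13R)-12-[(tert-butyldimethylsilyl)oxy]-13-{[(tert-butyldimethylsilyl)oxy]methyl}-4,5-epoxy-3,5,7-trimethyltetradec-2-enedioate, via phosphonate anion 33 (not isolated)
Conditions: 28 (3 equiv), NaH (2.8 equiv), THF, 0 °C; then 32, 0 °C to rt
Reagents that add atoms: none
Why: Horner–Wadsworth–Emmons olefination of the oxirane-activated methyl ketone should favour the E enoate, in which the ester lies trans to the larger oxirane-bearing substituent, and the weakly basic phosphonate anion should leave the C13 ester centre untouched.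

Step 22
Reactants: 34 fully protected diester
Product: 35 (2E,4S,5R,7S,12S,13R)-4,5-epoxy-12-hydroxy-13-(hydroxymethyl)-3,5,7-trimethyltetradec-2-enedioic acid (target)
Conditions: Bu4NF (excess), THF, 0 °C to rt; aq. NaH2PO4 (pH 4), EtOAc extraction
Reagents that add atoms: none
Why: Fluoride removes both silyl ethers and fragments both 2-(trimethylsilyl)ethyl esters (loss of ethene and fluorotrimethylsilane) in one operation without hydroxide or strong acid, so the oxirane, the E enoate and the β-hydroxy acid unit should survive.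

**Compound list**

1 | (R)-(+)-pulegone, (5R)-5-methyl-2-(propan-2-ylidene)cyclohexan-1-one | C[C@@H]1CCC(=C(C)C)C(=O)C1 | starting material
2 | (6R)-2,2,6-trimethyl-1-oxaspiro[2.5]octan-4-one (both spiro epimers) | C[C@@H]1CCC2(OC2(C)C)C(=O)C1 | intermediate
3 | (5R)-5-methyl-2-(phenylsulfanyl)cyclohexan-1-one (both C2 epimers) | C[C@@H]1CCC(Sc2ccccc2)C(=O)C1 | intermediate
4 | (5R)-2-(benzenesulfinyl)-5-methylcyclohexan-1-one (mixture at C2 and S) | C[C@@H]1CCC(S(=O)c2ccccc2)C(=O)C1 | intermediate
5 | (R)-5-methylcyclohex-2-en-1-one | C[C@@H]1CC=CC(=O)C1 | intermediate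
6 | trimethyl{[(3R,5R)-3,5-dimethylcyclohex-1-en-1-yl]oxy}silane | C[C@@H]1C[C@@H](C)C=C(O[Si](C)(C)C)C1 | intermediate
7 | (R)-3,5-dimethylcyclohex-2-en-1-one | O=C1C=C(C)C[C@@H](C)C1 | intermediate
8 | (1R,4R,6R)-4,6-dimethyl-7-oxabicyclo[4.1.0]heptan-2-one | O=C1[C@@H]2O[C@]2(C)C[C@@H](C)C1 | intermediate
9 | potassium enolate of 8 (enolate double bond towards the CH2 flank) | [K+].[O-]C1=C[C@H](C)C[C@@]2(C)O[C@@H]12 | intermediate
10 | (1R,4R,6R)-3-hydroxy-4,6-dimethyl-7-oxabicyclo[4.1.0]heptan-2-one (both C3 epimers) | O=C1[C@@H]2O[C@]2(C)C[C@@H](C)C1O | intermediate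
11 | 2,4,6-trimethyl-7-oxabicyclo[4.1.0]heptane-2,3-diol (oxirane and C4 methyl centres as in 8; mixture at C2 and C3) | CC1(O)[C@@H]2O[C@]2(C)C[C@@H](C)C1O | intermediate
12 | (R)-4-benzyloxazolidin-2-one | O=C1N[C@H](Cc2ccccc2)CO1 | starting material
13 | 3-(benzyloxy)propanoic acid | OC(=O)CCOCc1ccccc1 | starting material
14 | 3-(benzyloxy)propanoic pivalic anhydride | CC(C)(C)C(=O)OC(=O)CCOCc1ccccc1 | intermediate
15 | (R)-4-benzyl-3-[3-(benzyloxy)propanoyl]oxazolidin-2-one | O=C(CCOCc1ccccc1)N1[C@H](Cc2ccccc2)COC1=O | intermediate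
16 | methyl 4-chlorobutanoate | COC(=O)CCCCl | starting material
17 | 4-chlorobutanal | O=CCCCCl | intermediate
18 | dibutylboron Z-enolate of 15 | CCCCB(CCCC)O/C(=C\COCc1ccccc1)N1[C@H](Cc2ccccc2)COC1=O | intermediate
19 | (R)-4-benzyl-3-[(2R,3S)-2-[(benzyloxy)methyl]-6-chloro-3-hydroxyhexanoyl]oxazolidin-2-one | ClCCC[C@H](O)[C@@H](COCc1ccccc1)C(=O)N1[C@H](Cc2ccccc2)COC1=O | intermediate
20 | (R)-4-benzyl-3-[(2R,3S)-6-chloro-3-hydroxy-2-(hydroxymethyl)hexanoyl]oxazolidin-2-one | ClCCC[C@H](O)[C@@H](CO)C(=O)N1[C@H](Cc2ccccc2)COC1=O | intermediate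
21 | (R)-4-benzyl-3-[(2R,3S)-3-[(tert-butyldimethylsilyl)oxy]-2-{[(tert-butyldimethylsilyl)oxy]methyl}-6-chlorohexanoyl]oxazolidin-2-one | ClCCC[C@H](O[Si](C)(C)C(C)(C)C)[C@@H](CO[Si](C)(C)C(C)(C)C)C(=O)N1[C@H](Cc2ccccc2)COC1=O | intermediate
22 | (2R,3S)-3-[(tert-butyldimethylsilyl)oxy]-2-{[(tert-butyldimethylsilyl)oxy]methyl}-6-chlorohexaneperoxoic acid | ClCCC[C@H](O[Si](C)(C)C(C)(C)C)[C@@H](CO[Si](C)(C)C(C)(C)C)C(=O)OO | intermediate
23 | (2R,3S)-3-[(tert-butyldimethylsilyl)oxy]-2-{[(tert-butyldimethylsilyl)oxy]methyl}-6-chlorohexanoic acid | ClCCC[C@H](O[Si](C)(C)C(C)(C)C)[C@@H](CO[Si](C)(C)C(C)(C)C)C(=O)O | intermediate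
24 | 2-(trimethylsilyl)ethyl (2R,3S)-3-[(tert-butyldimethylsilyl)oxy]-2-{[(tert-butyldimethylsilyl)oxy]methyl}-6-chlorohexanoate | ClCCC[C@H](O[Si](C)(C)C(C)(C)C)[C@@H](CO[Si](C)(C)C(C)(C)C)C(=O)OCC[Si](C)(C)C | intermediate
25 | 2-(trimethylsilyl)ethyl (2R,3S)-3-[(tert-butyldimethylsilyl)oxy]-2-{[(tert-butyldimethylsilyl)oxy]methyl}-6-iodohexanoate | ICCC[C@H](O[Si](C)(C)C(C)(C)C)[C@@H](CO[Si](C)(C)C(C)(C)C)C(=O)OCC[Si](C)(C)C | intermediate
26 | {(4S,5R)-4-[(tert-butyldimethylsilyl)oxy]-5-{[(tert-butyldimethylsilyl)oxy]methyl}-6-oxo-6-[2-(trimethylsilyl)ethoxy]hexyl}triphenylphosphonium iodide | [I-].c1ccccc1[P+](c1ccccc1)(c1ccccc1)CCC[C@H](O[Si](C)(C)C(C)(C)C)[C@@H](CO[Si](C)(C)C(C)(C)C)C(=O)OCC[Si](C)(C)C | intermediate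
27 | (diethoxyphosphoryl)acetic acid | CCOP(=O)(CC(=O)O)OCC | starting material
28 | 2-(trimethylsilyl)ethyl 2-(diethoxyphosphoryl)acetate | CCOP(=O)(CC(=O)OCC[Si](C)(C)C)OCC | intermediate
29 | (2R)-3-[(2R,3R)-3-acetyl-2-methyloxiran-2-yl]-2-methylpropanal | CC(=O)[C@@H]1O[C@]1(C)C[C@@H](C)C=O | intermediate
30 | phosphorus ylide from 26 | c1ccccc1P(c1ccccc1)(c1ccccc1)=CCC[C@H](O[Si](C)(C)C(C)(C)C)[C@@H](CO[Si](C)(C)C(C)(C)C)C(=O)OCC[Si](C)(C)C | intermediate
31 | 2-(trimethylsilyl)ethyl (2R,3S,6Z,8R)-9-[(2R,3R)-3-acetyl-2-methyloxiran-2-yl]-3-[(tert-butyldimethylsilyl)oxy]-2-{[(tert-butyldimethylsilyl)oxy]methyl}-8-methylnon-6-enoate | CC(=O)[C@@H]1O[C@]1(C)C[C@@H](C)/C=C\CC[C@H](O[Si](C)(C)C(C)(C)C)[C@@H](CO[Si](C)(C)C(C)(C)C)C(=O)OCC[Si](C)(C)C | intermediate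
32 | 2-(trimethylsilyl)ethyl (2R,3S,8S)-9-[(2R,3R)-3-acetyl-2-methyloxiran-2-yl]-3-[(tert-butyldimethylsilyl)oxy]-2-{[(tert-butyldimethylsilyl)oxy]methyl}-8-methylnonanoate | CC(=O)[C@@H]1O[C@]1(C)C[C@@H](C)CCCC[C@H](O[Si](C)(C)C(C)(C)C)[C@@H](CO[Si](C)(C)C(C)(C)C)C(=O)OCC[Si](C)(C)C | intermediate
33 | sodium salt of 28 (phosphonate carbanion) | [Na+].CCOP(=O)(OCC)[CH-]C(=O)OCC[Si](C)(C)C | intermediate
34 | bis[2-(trimethylsilyl)ethyl] (2E,4S,5R,7S,12S,13R)-12-[(tert-butyldimethylsilyl)oxy]-13-{[(tert-butyldimethylsilyl)oxy]methyl}-4,5-epoxy-3,5,7-trimethyltetradec-2-enedioate | C/C(=C\C(=O)OCC[Si](C)(C)C)[C@@H]1O[C@]1(C)C[C@@H](C)CCCC[C@H](O[Si](C)(C)C(C)(C)C)[C@@H](CO[Si](C)(C)C(C)(C)C)C(=O)OCC[Si](C)(C)C | intermediate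
35 | (2E,4S,5R,7S,12S,13R)-4,5-epoxy-12-hydroxy-13-(hydroxymethyl)-3,5,7-trimethyltetradec-2-enedioic acid (CNP0468463.2) | C/C(=C\C(=O)O)[C@@H]1O[C@]1(C)C[C@@H](C)CCCC[C@H](O)[C@@H](CO)C(=O)O | target

**Step count**

Total: 22 steps. Longest linear sequence: 13 steps (steps 1–8 and 18–22, from 1 to 35).

**Steps most likely to fail**

Step 19. The ylide may also attack the oxirane-activated methyl ketone, the α-branched aldehyde may epimerize at C7 by enolization, or the ylide may be acylated by its own ester. The fallback is a Julia–Kocienski olefination, a less basic and more aldehyde-selective union; it sets out from chloride 24 and keto aldehyde 29 and comes back to the route at 32. Chloride 24 is treated with 1-phenyl-1H-tetrazole-5-thiol (K2CO3, NaI cat., DMF) to give the tetrazolyl sulfide F1, which is oxidized with H2O2 and (NH4)6Mo7O24 in EtOH to the tetrazolyl sulfone F2. KN(SiMe3)2 is then added to a mixture of F2 and 29 in 1,2-dimethoxyethane at −60 °C, so that the sulfonyl carbanion is trapped as it forms, giving the E alkene F3. Its geometry is immaterial, because diimide reduction under the conditions of step 20 converts it into 32.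

Step 7. The free enolate may be consumed by opening of the neighbouring oxirane or by addition to the sulfonimine by-product, and the α-ketol may isomerize through its enediol during basic work-up. The fallback is a Rubottom-type oxidation through the silyl enol ether; it sets out from 8 and comes back at 10. LiN(SiMe3)2 is added to 8 in the presence of Me3SiCl (THF, −78 °C), so that the enolate is silylated as it forms, giving the silyl enol ether F4. Catalytic OsO4 with N-methylmorpholine N-oxide in acetone/water then dihydroxylates the enol ether, and the resulting hemiketal collapses to 10 with loss of trimethylsilanol.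

Step 6. Facial discrimination by a single remote methyl group may be incomplete and leave some cis-epoxide. The fallback adds catalyst control to substrate control; it sets out from 7, comes back at 8 and makes no new compound (F0). The enone is epoxidized with aqueous H2O2 through its iminium ion with a chiral primary amine salt (a 9-amino-9-deoxy-epi-cinchona alkaloid as its trifluoroacetate), using the pseudoenantiomer whose face preference matches that of the substrate, so that reagent and substrate bias should reinforce each other.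

**Further compounds**

F1 | step 19 | 2-(trimethylsilyl)ethyl (2R,3S)-3-[(tert-butyldimethylsilyl)oxy]-2-{[(tert-butyldimethylsilyl)oxy]methyl}-6-[(1-phenyl-1H-tetrazol-5-yl)sulfanyl]hexanoate | c1ccccc1-n1nnnc1SCCC[C@H](O[Si](C)(C)C(C)(C)C)[C@@H](CO[Si](C)(C)C(C)(C)C)C(=O)OCC[Si](C)(C)C
F2 | step 19 | 2-(trimethylsilyl)ethyl (2R,3S)-3-[(tert-butyldimethylsilyl)oxy]-2-{[(tert-butyldimethylsilyl)oxy]methyl}-6-[(1-phenyl-1H-tetrazol-5-yl)sulfonyl]hexanoate | c1ccccc1-n1nnnc1S(=O)(=O)CCC[C@H](O[Si](C)(C)C(C)(C)C)[C@@H](CO[Si](C)(C)C(C)(C)C)C(=O)OCC[Si](C)(C)C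
F3 | step 19 | 2-(trimethylsilyl)ethyl (2R,3S,6E,8R)-9-[(2R,3R)-3-acetyl-2-methyloxiran-2-yl]-3-[(tert-butyldimethylsilyl)oxy]-2-{[(tert-butyldimethylsilyl)oxy]methyl}-8-methylnon-6-enoate | CC(=O)[C@@H]1O[C@]1(C)C[C@@H](C)/C=C/CC[C@H](O[Si](C)(C)C(C)(C)C)[C@@H](CO[Si](C)(C)C(C)(C)C)C(=O)OCC[Si](C)(C)C
F4 | step 7 | trimethylsilyl enol ether of 8 (enol double bond towards the CH2 flank) | C[Si](C)(C)OC1=C[C@H](C)C[C@@]2(C)O[C@@H]12
F0 | step 6 | none | none
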